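(The numbers in the tables were generated by integration from invented constants, noise included.)

Read in molar rather than in percent of the charge, the two earlier runs show one number, and a repeat of the run should watch that number.

| flask | starting material | catalyst | remark | time |
|---|---|---|---|---|
| Thursday's | 0.80 M | 1.3 mol% | the very flask that is asked about, followed so far |  |
| Friday's | 0.40 M | 1.3 mol% | run made earlier |  |
| flask | 0.80 M | 1.3 mol% |  | 5.0 min |

| run | time / s | target / % | crystals / % |
|---|---|---|---|
| Thursday's | 15.0 | 37 | 18 |
| Thursday's | 30.0 | 62 | 42 |
| Thursday's | 50.0 | 76 | 58 |
| Thursday's | 60.0 | 81 | 64 |
| Thursday's | 80.0 | 89 | 67 |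
| Thursday's | 90.0 | 90 | 72 |
| Thursday's | 120 | 92 | 72 |
| Friday's | 10.0 | 19 | 0 |
| Friday's | 15.0 | 21 | 2 |
| Friday's | 20.0 | 26 | 0 |
| Friday's | 30.0 | 35 | 0 |
| Friday's | 50.0 | 54 | 18 |
| Friday's | 80.0 | 69 | 31 |
| Friday's | 120 | 80 | 41 |

(scatter of a reading: 1.5 percentage points)

- amount of target and crystals together at 5.0 min, in percent of the starting material charged
- concentration of target in solution at 5.0 min, in percent of saturation

- amounts and yields of target count crystals too
- given per volume of solution although it is solid: crystals

Crystals are counted inside target, so target minus crystals, times the starting concentration, is [target] in solution. In Thursday's flask this averages 0.154 M from 60.0 s to 120 s. In Friday's flask it averages 0.151 M from 50.0 s to 120 s, although there it is twice Thursday's share of the charge. These are two ways from two different charges, and they part by 0.42 percentage points of Thursday's charge, against a scatter of 1.5 points per reading. Their mean, 0.152 M, is taken here, as a reading with that scatter, for the ceiling on [target] while crystals stand, the solubility.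

Thursday's flask already reads 0.152 M in solution at 15.0 s, so the exchange with crystals can be taken as in balance. Its crystals read 72% at 120 s, while the ceiling holds 19.0% of the charge in solution, so this reckoning keeps the solution saturated at the asked time. For the total, target in Thursday's flask reads 90% at 90.0 s and 92% at 120 s, and from these this reckoning expects the answer a little above the last reading, with no sharper estimate.

The forecast gives 95% and 100%, with “no noticeable supersaturation”.

The flask gives 93.3% and 100%, with starting material at 0% and side product at 6.73%.

    starting material + catalyst → catalyst + target (k = 3.20 M⁻¹ s⁻¹)
    starting material → side product (k = 0.00240 s⁻¹)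
    crystals ⇌ target, rate k3*(cs3 - [target]) while solid is left; crystals form when [target] > cs3 (solubility = 0.150 M, k = 4.80 s⁻¹)

With that total, the ceiling gives crystals of 74.2% in the asked flask, which holds 74.5%. Going down from the asked flask, the total has moved by 5 points at 0.441 M of starting material with the loading and time held, or at 0.72 mol% of catalyst with the other amounts and the time held. In a neighbouring flask with 0.32 M of starting material, its loading and time held, the ceiling holds 47.5% of the charge in solution, so a total of 84.0% leaves 36.5% as crystals. The computed neighbouring flask holds 37.1% of crystals, within a total of 84.0%.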